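Target over side product A reads 0.588, 0.596 and 0.596 in the teal run at 3.00 h, 6.00 h and 15.0 h, and your choice of charging half the teal partner hangs on what this ratio does next.

| flask | starting material | partner | remark | time |
|---|---|---|---|---|
| teal | 10 mM | 100 mM (in portions, 4) | run made earlier; portions every 30 min |  |
| flask | 10 mM | 50.0 mM (in portions, 4) | the portions of partner follow each other after 30 min, the first at the start | 15 d |

- teal (time / h: target / %, side product A / %): 3.00: 20, 34; 6.00: 28, 47; 15.0: 34, 57; 40.0: 31, 57

(standard deviation of a reading: 1.5 percentage points)

- percent here means starting material units held: one side product B counts as two
- the numbers in the tables scatter by 1.5 percentage points (one standard deviation)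

- the target standing at 15 d, as a percentage of the starting material charged
- the side product A standing at 15 d, as a percentage of the starting material charged
- the side product B standing at 15 d, as a percentage of the starting material charged

1. Starting material is the limiting reagent by charge, with 10 mM charged against 50.0 mM of partner in the flask. I reckon its balance at full conversion: target, side product A and side product B add up to 100% of the charge.

2. In the teal run, side product A reads 57% at 15.0 h and 57% at 40.0 h. Target moves 3 percentage points, against a scatter of 2.1 points on a difference of two readings. So I pool them as one end state: target 32.5%, and a gap of 10.5%, which I read as side product B.

3. Target over side product A, divided by the partner charge, reads 0.00570 mM⁻¹: this selectivity per partner is what I carry. My own assumption, which one partner level cannot show, is that target takes partner while both side products take none. On the same assumption, I hold side product B over side product A at the teal reading of 0.184.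

4. For the flask, I reckon target over side product A at 0.285. The balance then gives side product A 68.1%, target 19.4% and side product B 12.5%. That reckoned target is less than the 32.5% pooled from the teal run, so if target is your aim, keep 100 mM of partner.

5. The forecast says target 14% (8% to 23%), side product A 51% (45% to 57%) and side product B 35% (24% to 44%). It holds that “both form in parallel with the same dependence on partner”, which differs from my step 3.

    starting material + partner → target (k = 1.82 M⁻¹ h⁻¹)
    starting material → side product A (k = 0.190 h⁻¹)
    2 starting material → side product B (k = 4.13 M⁻¹ h⁻¹)
    partner → decomposed reagent (k = 0.120 h⁻¹)

The flask holds target 17.8%, side product A 68.2% and side product B 14.0% at 15.0 d, so target over side product A is 0.261 against the 0.285 reckoned. For the neighbour flask, charged with 30 mM of partner, the selectivity per partner gives a ratio of 0.171. The balance then gives side product A 73.8%, target 12.6% and side product B 13.6%. At 15.0 d, that neighbour flask stands at target 11.4%, side product A 73.6% and side product B 15.1%.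

The data are simulated on assumed constants; scatter was added.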